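As the chemist ranking violet, ochre, red and teal, I began with what L has left after G.

| setting | dusk | noon | violet | ochre | red | teal |
|---|---|---|---|---|---|---|
| Q | 0.10 M | 0.10 M | 0.10 M | 0.10 M | 0.10 M (in portions, 4, over 30 h) | 0.10 M (fed, over 30 h) |
| L | 0.080 M | 0.080 M | 0.0800 M | 0.0800 M (fed, over 30 h) | 0.0800 M | 0.0800 M |
| G | 0.050 M | 0.025 M | 0.0500 M | 0.0500 M | 0.0500 M | 0.0500 M |
| remark | run made earlier | run made earlier | everything together at the start | all else is in the flask from the start; the feed brings no volume worth counting | first portion at the start, last at 30 h | all else is in the flask from the start; the feed brings no volume worth counting |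
| time |  |  | 3.0 d | 3.0 d | 3.0 d | 3.0 d |

- dusk (time / h: X / %, J / %, Q / %): 6.00: 7, 0, 21; 12.0: 8, 0, 11; 20.0: 0, 0, 11; 25.0: 2, 2, 8; 30.0: 0, 0, 9; 40.0: 1, 1, 5
- noon (time / h: X / %, J / %, Q / %): 1.00: 16, 0, 50; 2.00: 21, 0, 37; 3.00: 22, 1, 31; 4.00: 19, 0, 25; 5.00: 15, 0, 21; 6.00: 14, 0, 20; 8.00: 14, 1, 17

(each reading ± 1.5 percentage points)

- a species is counted by the Q in it: one D counts as two
- on the list of suspects stand: G + L -> E; 2 Q -> D; Q + L <-> X; X -> J

- the best flask by share of X in X plus J; "all alike" if 1.5 percentage points covers them all (violet / ochre / red / teal / all alike)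
- share of X in X plus J at the end, violet
- share of X in X plus J at the end, ochre
- share of X in X plus J at the end, red
- share of X in X plus J at the end, teal

I took G + L → E to run until G was gone, G being the limiting reagent of that pair. Spare L in dusk is then 30.0% of the Q charge, and in noon 55.0%, about twice as much. Yet the last X reading is 14% in noon and 1% in dusk, which looks contradictory.

Q + L ⇌ X clears this up, because X follows Q as well as L, and the last Q readings are 17% in noon and 5% in dusk. So I reckoned with the holding ratio, X over Q at balance, which is proportional to free L. At the last noon reading, X over Q is 0.824 and free L is 41.0% of the Q charge, so the factor reads 2.01.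

Violet, ochre, red and teal have the same charges, so each gets spare L of 30.0% and a holding ratio of 0.603. For dusk's last reading this gives X of 3.02%, within two scatters of the reading. The dusk readings at 6.00 h and 20.0 h lie further under, though the one at 12.0 h lies over, so I held the ratio as a high figure. By this ratio X follows the Q left in each flask, and the share sets J against that X; the last noon J reading is less than the scatter.

The forecast gave teal as best, with 17%, 16%, 30% and 35% for violet, ochre, red and teal, taking X at the end as “a tiny residue”.

The flasks gave 88.5%, 95.5%, 89.9% and 89.8%, so ochre is best. X over Q ended at 0.497 in violet and 0.501 in ochre, under my 0.603.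

    G + L → E (k = 52.0 M⁻¹ h⁻¹)
    2 Q → D (k = 3.40 M⁻¹ h⁻¹)
    Q + L ⇌ X (K = 17.0 M⁻¹, k = 7.40 M⁻¹ h⁻¹)
    X → J (k = 6.50 × 10⁻⁴ h⁻¹)

In violet, the half-life of X by loss to J alone, 44 d, is long against the 3.0 d of the run. Violet ended with X at 1.40% and J at 0.182%.

In a neighbour flask, violet with 0.20 M of L, spare L is 150% of the Q charge, so the same factor gives a ratio of 3.01, again a high figure. The computed flask ends with X at 11.8% and Q at 4.94%, a ratio of 2.39, and a share of 92.1%.

(All runs are calculated with constants of no real substance; noise was put on by code.)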